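## Structural features

CJ-13,103 (15) is a phthalide: a benzene ring fused through C3a and C7a to a five-membered lactone (C1 carbonyl, O2, C3), with methoxy groups on C5 and C7, the latter flanking the lactone carbonyl. C3 is the only stereocentre, (S), benzylic and oxygen-bearing; it carries an unbranched sixteen-carbon chain (C1' to C16') whose C12' and C15' carbons are ketones, a 1,4-diketone ending in the C16' methyl group. No neighbouring stereocentre exists from which the configuration could be relayed, so it must come from a reagent or catalyst acting on a flat precursor. The fragile parts are the 1,4-diketone (cyclopentenone formation with base, furan formation under dehydrating acid), the lactone (hydride reagents, hard nucleophiles) and the C3–H bond, which strong base would remove. The real difficulty is to create one benzylic C–O stereocentre in a molecule that holds two further ketones far down the chain, without a protecting-group campaign. The key step uses the fact that C1–O2–C3 is at the same overall oxidation level as an aldehyde at C1 and a ketone at C3 placed ortho on C7a and C3a; a metal that has entered the C1–H bond can reach only the C3 carbonyl, through a six-membered chelate, and never C12' or C15'. The rest maps onto cheap building blocks: the dimethoxylated ring with C1 attached is a commercial bromo aldehyde whose bromine marks C3a, C12' to C16' with both ketone oxygens are latent in a 2-methylfuran ring, and C3 with C1' to C11' are the twelve carbons of a bromo acid. The phthalide locants are used below for the corresponding atoms of every earlier compound.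

## Logic of the disconnections

15 is opened at O2–C1, and the hydrogen on C3 is returned to C1, which gives the achiral isomer 14. The cut is made here because ring, stereocentre and correct oxidation level then arise together in a redox-neutral final operation, with no protecting group and no stereocentre to carry through the route. The demand on the forward step is a catalyst that distinguishes the two faces of the C3 carbonyl, leaves C12' and C15' alone, tolerates the C7 methoxy group beside the aldehyde and avoids decarbonylation.

14 is traced back to 12, passing through 13. The C1 aldehyde is folded into a dioxolane, and the two ketone oxygens at C12' and C15' into one furan oxygen, so that C12' to C15' become the four furan ring carbons. This makes every carbonyl except C3 inert to carbanions at no cost in extra protection steps. The demand is one aqueous acid treatment that opens the furan without letting the liberated keto aldehyde undergo aldol chemistry.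

12 is cut at C3–C3a into 9 and 7, by way of 10 and 11. This is the only carbon–carbon bond between arene and chain, so the cut is fully convergent and leaves an aryl anion and an acyl cation equivalent. The demand is that halogen–metal exchange outruns proton abstraction, that the anion stays at C3a, and that addition stops at the ketone.

9 goes back to 8 by removing the acetal, which costs one step and makes the aldehyde compatible with the organolithium.

7 is cut at the amide C–N bond to 5, through 6; this is a routine activation of the acid and brings the chain to a storable acid.

5 is cut at C11'–C12', the bond between the chain and the furan, into 1 and 2, through 3 and 4. A furyl anion and a primary bromide are the natural partners, and both are commercial. The demand is an alkylation that proceeds in the presence of a carboxylate, which requires a second equivalent of the anion and a polar cosolvent.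

## Other disconnections considered

Alternative 1: The cut is the arene bond C3a–C7a, so the benzene ring is taken apart into a linear polyketide chain in which C1 and the C7 oxygen are tied into a dioxinone.
- Forward key step: the diketo-dioxinone A2, 6-[(5S)-5-(tert-butyldimethylsilyloxy)-16-(5-methylfuran-2-yl)-2,4-dioxohexadecyl]-2,2-dimethyl-4H-1,3-dioxin-4-one, would be treated with Et3N and then mild acid. The dioxinone α-carbon (future C7a) should add to the ketone next to the silyloxy carbon (future C3a), and dehydration and enolisation should give the arene A1, 5-[(1S)-1-(tert-butyldimethylsilyloxy)-12-(5-methylfuran-2-yl)dodecyl]-7-hydroxy-2,2-dimethyl-4H-1,3-benzodioxin-4-one.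
- In favour: the oxygenation pattern is fixed by the chain with no regiochemical question, and the step is metal-free and mild.
- In favour, and better than the chosen plan for analogue work: the C5 oxygen appears as a free phenol while the C7 oxygen stays locked, whereas the chosen plan fixes both as methyl ethers from the start.
- Against: the ring with both methoxy groups and C1 can be bought, so building it spends steps on atoms that cost nothing in the chosen plan.
- Against: the stereocentre must exist before the key step and sits alpha to the acceptor ketone inside a β-diketone, where the amine base can enolise it.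
- Against: A1 is still about four operations from 15 (O-methylation, desilylation with lactonisation onto the dioxinone carbonyl, methylation of the freed C7 phenol, furan hydrolysis), and A2 itself needs an enantiopure α-silyloxy acyl donor and a dioxinone dianion acylation.
- Comparison: on structure both key steps close exactly one ring (equal), but this one forms no stereocentre. On mechanism it is the better in catalyst cost and operational simplicity and the worse in configurational safety. On step economy it would be roughly twice as long.

Alternative 2: The cut is the pair of arene bonds C3a–C4 and C7–C7a.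
- Forward key step: the diene A5, 1,3-dimethoxycyclohexa-1,3-diene, and the ynoate A4, methyl (4S)-4-(tert-butyldimethylsilyloxy)-16,19-dioxoicos-2-ynoate, would be heated together. A [4+2] addition and loss of the two-carbon bridge in a retro-[4+2] step should give the benzoate A3, methyl 2-[(1S)-1-(tert-butyldimethylsilyloxy)-13,16-dioxoheptadecyl]-4,6-dimethoxybenzoate.
- In favour, and better than the chosen key step on bond count: two skeletal C–C bonds form in one reagent-free operation.
- In favour: the regiochemistry should follow from pairing the unsubstituted, nucleophilic diene terminus with the ynoate β-carbon, and the stereocentre is only a spectator in a neutral thermal step.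
- In favour, and close to equal with the chosen plan: A3 is one acidic desilylation–lactonisation from 15, so the end game is almost as short.
- Against: the arene is again built although it can be bought, the diene is an acid- and air-sensitive bis-enol ether, and the ynoate is branched and bulky at its reacting terminus.
- Against: the extrusion is expected to need temperatures well above 100 °C.
- Against: enantiopure A4 requires an asymmetric propargylic reduction or alkynylation in a chain that already holds two ketones or their protected forms, so the ketone-discrimination problem is moved earlier, not removed.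
- Comparison: on structure it builds more of the skeleton per step. On mechanism it avoids a precious metal in the ring-forming step but pays with harsh heating. On step economy it would be longer by several steps, because the chiral ynoate costs about as much as the whole chosen route.

Alternative 3: The cut is both bonds from the lactone atoms to the arene, C3–C3a and C7a–C1.
- Forward key step: the carbamate A7, 12-[2-[2-(2-methyl-1,3-dioxolan-2-yl)ethyl]-1,3-dioxolan-2-yl]dodecyl N,N-diisopropylcarbamate, would be deprotonated at its O–CH2 carbon (future C3) with s-BuLi and (+)-sparteine. An aryne would be released in the same flask from the iodo triflate A8, 2-iodo-3,5-dimethoxyphenyl trifluoromethanesulfonate, with n-BuLi. The carbanion should add to the aryne carbon remote from the neighbouring methoxy group, and the aryl anion then formed at C7a should attack the carbamate carbonyl and expel the dialkylamide. The product would be the ketal-protected phthalide A6, (3S)-5,7-dimethoxy-3-{11-[2-[2-(2-methyl-1,3-dioxolan-2-yl)ethyl]-1,3-dioxolan-2-yl]undecyl}-2-benzofuran-1(3H)-one.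
- In favour, and clearly better than the chosen key step on bonds per operation: it is the most convergent plan, with two C–C bonds, the ring and the stereocentre formed in one flask.
- In favour: the usual preference of an alkoxy-substituted aryne for attack at the distal carbon fits the required regiochemistry, and retention at the lithiated carbon would lead from the (+)-sparteine complex to the (S) product.
- Against: three organolithium events must be kept apart at low temperature. n-BuLi has to exchange iodine on A8 without adding to the aryne or disturbing the lithiated form of A7.
- Against: the stereochemical course of aryne capture by such a carbanion is not secure.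
- Against: the diisopropylcarbamoyl group is built to resist nucleophiles.
- Against: the chiral diamine is stoichiometric.
- Against: both chain ketones must be ketalised beforehand and released afterwards.
- Comparison: on structure this plan is superior in convergence. On mechanism it rests on an untested sequence of reactive intermediates, whereas the chosen key step has a direct counterpart on the same substrate class. On step economy the preparation of A7 and A8 plus the deprotection would bring it to about eight or nine steps against six.

Key step: step 6

Assumption: the sense of induction of DuanPhos is carried over from 2-alkanoylbenzaldehydes without ring substituents; should a trial show the opposite sense for 14, the (1R,1'R,2S,2'S) ligand would be used under the same conditions.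

## Route

Step 1
Reactants: 1 2-methylfuran; 2 12-bromododecanoic acid
Product: 5 12-(5-methylfuran-2-yl)dodecanoic acid, via 5-methyl-2-furyllithium 3 (not isolated), via lithium 12-bromododecanoate 4 (not isolated)
Conditions: 1 (2.3 equiv), n-BuLi (2.2 equiv), THF, 0 °C; then 2 (1.0 equiv), THF/DMPU, −78 °C to rt; aq HCl to pH 3
Reagents that add atoms: none
Why: n-BuLi removes the free α-hydrogen of 1 to give 3; one equivalent of 3 converts 2 into its carboxylate 4 and a second displaces the primary bromide in an SN2 alkylation of a heteroaryllithium, the same reaction type as the alkylation of lithium acetylides by ω-bromo carboxylates. The carboxylate is a poor electrophile for the stabilised furyl anion at or below room temperature, and DMPU keeps 4 in solution and speeds the substitution.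

Step 2
Reactants: 5 12-(5-methylfuran-2-yl)dodecanoic acid
Product: 7 N-methoxy-N-methyl-12-(5-methylfuran-2-yl)dodecanamide, via acyl imidazole 6 (not isolated)
Conditions: CDI (1.1 equiv), CH2Cl2, rt; then MeNHOMe·HCl (1.3 equiv), rt
Reagents that add atoms: N,O-dimethylhydroxylamine hydrochloride (CNOC.Cl)
Why: Weinreb amide formation through the acyl imidazole 6; the medium is never strongly acidic, so the acid-sensitive furan is not touched.

Step 3
Reactants: 8 2-bromo-4,6-dimethoxybenzaldehyde
Product: 9 2-(2-bromo-4,6-dimethoxyphenyl)-1,3-dioxolane
Conditions: HOCH2CH2OH (5 equiv), TsOH·H2O (cat.), toluene, reflux, Dean–Stark; Et3N quench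
Reagents that add atoms: ethylene glycol (OCCO)
Why: Acid-catalysed acetalisation driven by azeotropic removal of water; the cyclic acetal is chosen over a dimethyl acetal because the electron-rich aryl acetal must survive chromatography and the organolithium step.

Step 4
Reactants: 9 2-(2-bromo-4,6-dimethoxyphenyl)-1,3-dioxolane; 7 N-methoxy-N-methyl-12-(5-methylfuran-2-yl)dodecanamide
Product: 12 1-[2-(1,3-dioxolan-2-yl)-3,5-dimethoxyphenyl]-12-(5-methylfuran-2-yl)dodecan-1-one, via aryllithium 10 (not isolated), via lithium hemiaminal alkoxide 11 (not isolated)
Conditions: 9 (1.2 equiv), n-BuLi (1.15 equiv), THF, −78 °C; then 7 (1.0 equiv), −78 to 0 °C; H2O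
Reagents that add atoms: none
Why: Bromine–lithium exchange at −78 °C is faster than any deprotonation and places lithium on the carbon that becomes C3a, where the neighbouring dioxolane oxygen holds it. Weinreb ketone synthesis: 10 adds once to 7 and the chelated adduct 11 persists until the aqueous quench, so no tertiary alcohol can form.

Step 5
Reactants: 12 1-[2-(1,3-dioxolan-2-yl)-3,5-dimethoxyphenyl]-12-(5-methylfuran-2-yl)dodecan-1-one
Product: 14 2,4-dimethoxy-6-(13,16-dioxoheptadecanoyl)benzaldehyde, via furan keto aldehyde 13 (not isolated)
Conditions: AcOH/H2O (3:1), H2SO4 (cat.), 75 °C, N2, dilute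
Reagents that add atoms: water (O)
Why: Acetal hydrolysis of the electron-rich aryl dioxolane is fast and gives 13; protonation of the 2,5-dialkylfuran at an α-carbon, addition of water and ring opening (the reverse of a Paal–Knorr furan synthesis) then free the 1,4-diketone, with the excess of water holding the equilibrium on the open side. The aldehyde of 14 is conjugated with two methoxy donors and flanked by two ortho substituents, which should make it a weak acceptor for an aldol with the C3 ketone enol.

Step 6
Reactants: 14 2,4-dimethoxy-6-(13,16-dioxoheptadecanoyl)benzaldehyde
Product: 15 CJ-13,103, (3S)-5,7-dimethoxy-3-(12,15-dioxohexadecyl)-2-benzofuran-1(3H)-one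
Conditions: [Rh(cod)Cl]2 (2.5 mol %), (1S,1'S,2R,2'R)-DuanPhos (5 mol %), AgNO3 (5 mol %), toluene, 90 °C
Reagents that add atoms: none
Why: AgNO3 strips chloride from [Rh(cod)Cl]2 so that a DuanPhos-bound monovalent rhodium nitrate with open sites forms, and this inserts into the aldehyde C1–H bond of 14 to give a trivalent acyl rhodium hydride. The C3 ketone oxygen, held ortho on C3a, binds the metal in a six-membered chelate (Rh, C1, C7a, C3a, C3, O) that occupies the site needed for CO de-insertion and so holds back decarbonylation. The C3 carbonyl then inserts into Rh–H, the enantiodetermining event, which puts hydrogen on C3 and gives a six-membered acyl rhodium alkoxide. C–O reductive elimination joins O2 to the acyl carbon C1; the five-membered lactone closes by contraction of that six-membered rhodacycle (formally a 5-exo-trig acylation of the C3 oxygen) and monovalent rhodium is returned. The closest known reaction type is the rhodium bisphosphine hydroacylation of 2-acylbenzaldehydes to 3-substituted phthalides, an intramolecular asymmetric Tishchenko-type isomerisation. The C3 configuration is under ligand control alone: the chelate is rigid, the C2-symmetric bisphospholane leaves one face of the C3 carbonyl open to the hydride, and the (1S,1'S,2R,2'R) enantiomer is expected to give the (S) lactone. The step needs chemoselectivity among three ketones and freedom from aldol chemistry: only the C3 carbonyl can chelate the acyl rhodium, C12' and C15' could react only intermolecularly or through macrocyclic chelates, and the medium is neutral, so the 1,4-diketone and the enolisable keto aldehyde are not disturbed.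

## Compound list

1 | 2-methylfuran | Cc1ccco1 | starting material
2 | 12-bromododecanoic acid | OC(=O)CCCCCCCCCCCBr | starting material
3 | 5-methyl-2-furyllithium | Cc1ccc([Li])o1 | intermediate
4 | lithium 12-bromododecanoate | [Li+].[O-]C(=O)CCCCCCCCCCCBr | intermediate
5 | 12-(5-methylfuran-2-yl)dodecanoic acid | OC(=O)CCCCCCCCCCCc1ccc(C)o1 | intermediate
6 | 1-[12-(5-methylfuran-2-yl)dodecanoyl]-1H-imidazole | O=C(CCCCCCCCCCCc1ccc(C)o1)n1ccnc1 | intermediate
7 | N-methoxy-N-methyl-12-(5-methylfuran-2-yl)dodecanamide | CON(C)C(=O)CCCCCCCCCCCc1ccc(C)o1 | intermediate
8 | 2-bromo-4,6-dimethoxybenzaldehyde | COc1cc(Br)c(C=O)c(OC)c1 | starting material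
9 | 2-(2-bromo-4,6-dimethoxyphenyl)-1,3-dioxolane | COc1cc(Br)c(C2OCCO2)c(OC)c1 | intermediate
10 | [2-(1,3-dioxolan-2-yl)-3,5-dimethoxyphenyl]lithium | COc1cc(OC)c(C2OCCO2)c([Li])c1 | intermediate
11 | lithium 1-[2-(1,3-dioxolan-2-yl)-3,5-dimethoxyphenyl]-1-[methoxy(methyl)amino]-12-(5-methylfuran-2-yl)dodecan-1-olate (racemic) | COc1cc(OC)c(C2OCCO2)c(c1)C(O[Li])(N(C)OC)CCCCCCCCCCCc3ccc(C)o3 | intermediate
12 | 1-[2-(1,3-dioxolan-2-yl)-3,5-dimethoxyphenyl]-12-(5-methylfuran-2-yl)dodecan-1-one | COc1cc(OC)c(C2OCCO2)c(c1)C(=O)CCCCCCCCCCCc3ccc(C)o3 | intermediate
13 | 2,4-dimethoxy-6-[12-(5-methylfuran-2-yl)dodecanoyl]benzaldehyde | COc1cc(OC)c(C=O)c(c1)C(=O)CCCCCCCCCCCc3ccc(C)o3 | intermediate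
14 | 2,4-dimethoxy-6-(13,16-dioxoheptadecanoyl)benzaldehyde | COc1cc(OC)c(C=O)c(c1)C(=O)CCCCCCCCCCCC(=O)CCC(C)=O | intermediate
15 | CJ-13,103, (3S)-5,7-dimethoxy-3-(12,15-dioxohexadecyl)-2-benzofuran-1(3H)-one | COc1cc(OC)c2c(c1)[C@H](CCCCCCCCCCCC(=O)CCC(C)=O)OC2=O | target

## Step count and least certain steps

Total: 6 steps. Longest linear sequence: 5 steps (steps 1, 2, 4, 5, 6 from 1 and 2); step 3 lies on the one-step arene branch.

Step 6 (key step). The most likely failure is slow or unselective turnover caused by the C7 methoxy group. It crowds the C1–H bond and can compete with the C3 ketone as a donor to the acyl rhodium, which would open the way to decarbonylation or lower the facial selectivity of hydride transfer. The fallback reaches the same lactone by reduction instead of isomerisation and sets out from 14. Oxidation with NaClO2, NaH2PO4 and 2-methyl-2-butene in t-BuOH/H2O would give 2,4-dimethoxy-6-(13,16-dioxoheptadecanoyl)benzoic acid F1. MeI and K2CO3 in DMF would turn its carboxylate into methyl 2,4-dimethoxy-6-(13,16-dioxoheptadecanoyl)benzoate F2. Asymmetric transfer hydrogenation with RuCl(p-cymene)[(S,S)-TsDPEN] in HCO2H/Et3N, a catalyst type that reduces aryl ketones far faster than dialkyl ketones, should give methyl 2-[(1S)-1-hydroxy-13,16-dioxoheptadecyl]-4,6-dimethoxybenzoate F3. This lactonises in the flask and the fallback comes back to the route at 15. The catalyst enantiomer is chosen by analogy with simple aryl alkyl ketones.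

Step 5. The most likely failure is an acid-catalysed aldol between the enol of the C3 ketone and the freed aldehyde, closing a five-membered carbocycle, during the slower furan opening. Incomplete opening is also possible, because the furan–diketone interconversion is an equilibrium. The fallback changes the order of events and sets out from 12. Pyridinium p-toluenesulfonate in acetone/H2O at room temperature would remove only the acetal and give 13, now isolated. The catalyst system of step 6 would convert 13 into (3S)-5,7-dimethoxy-3-[11-(5-methylfuran-2-yl)undecyl]-2-benzofuran-1(3H)-one F4. The furan would then be opened with AcOH/H2O and catalytic H2SO4 on the lactone, which has no aldehyde left and whose C3 is not prone to ionisation because both methoxy groups are meta to C3a. This fallback comes back to the route at 15.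

Step 1. The most likely failure is incomplete alkylation, because the lithium carboxylate is poorly soluble, together with competing addition of the furyl anion to the carboxylate carbon. The fallback inverts the polarity and sets out from 2. Esterification with MeOH and catalytic H2SO4 would give methyl 12-bromododecanoate F5. Zinc dust with LiCl in THF at 50 °C would insert to give (12-methoxy-12-oxododecyl)zinc bromide F6. Negishi coupling with commercial 2-bromo-5-methylfuran under Pd(OAc)2 and SPhos would give methyl 12-(5-methylfuran-2-yl)dodecanoate F7. Treatment with MeNHOMe·HCl and i-PrMgCl in THF at −10 °C would convert the ester directly into the amide, and the fallback comes back to the route at 7.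

Step 4. The most likely failure is proton transfer instead of acylation: either migration of lithium to the ring position between the two methoxy groups or enolisation of 7 by the hindered aryllithium, both of which return debrominated arene. The fallback uses a softer aryl metal and a more reactive electrophile and sets out from 7 and 9. Reduction of 7 with i-Bu2AlH in THF at −78 °C would give 12-(5-methylfuran-2-yl)dodecanal F8. Magnesium turnings with LiCl in THF would convert 9 into [2-(1,3-dioxolan-2-yl)-3,5-dimethoxyphenyl]magnesium bromide F9. Addition of F9 to F8 would give racemic 1-[2-(1,3-dioxolan-2-yl)-3,5-dimethoxyphenyl]-12-(5-methylfuran-2-yl)dodecan-1-ol F10. Oxidation with Dess–Martin periodinane buffered by NaHCO3 in CH2Cl2 would bring the fallback back to the route at 12.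

## Further compounds

F1 | step 6 | 2,4-dimethoxy-6-(13,16-dioxoheptadecanoyl)benzoic acid | COc1cc(OC)c(C(O)=O)c(c1)C(=O)CCCCCCCCCCCC(=O)CCC(C)=O
F2 | step 6 | methyl 2,4-dimethoxy-6-(13,16-dioxoheptadecanoyl)benzoate | COc1cc(OC)c(C(=O)OC)c(c1)C(=O)CCCCCCCCCCCC(=O)CCC(C)=O
F3 | step 6 | methyl 2-[(1S)-1-hydroxy-13,16-dioxoheptadecyl]-4,6-dimethoxybenzoate | COc1cc(OC)c(C(=O)OC)c(c1)[C@H](CCCCCCCCCCCC(=O)CCC(C)=O)O
F4 | step 5 | (3S)-5,7-dimethoxy-3-[11-(5-methylfuran-2-yl)undecyl]-2-benzofuran-1(3H)-one | COc1cc(OC)c2c(c1)[C@H](CCCCCCCCCCCc3ccc(C)o3)OC2=O
F5 | step 1 | methyl 12-bromododecanoate | COC(=O)CCCCCCCCCCCBr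
F6 | step 1 | (12-methoxy-12-oxododecyl)zinc bromide | COC(=O)CCCCCCCCCCC[Zn]Br
F7 | step 1 | methyl 12-(5-methylfuran-2-yl)dodecanoate | COC(=O)CCCCCCCCCCCc1ccc(C)o1
F8 | step 4 | 12-(5-methylfuran-2-yl)dodecanal | O=CCCCCCCCCCCCc1ccc(C)o1
F9 | step 4 | [2-(1,3-dioxolan-2-yl)-3,5-dimethoxyphenyl]magnesium bromide | COc1cc(OC)c(C2OCCO2)c([Mg]Br)c1
F10 | step 4 | 1-[2-(1,3-dioxolan-2-yl)-3,5-dimethoxyphenyl]-12-(5-methylfuran-2-yl)dodecan-1-ol (racemic) | COc1cc(OC)c(C2OCCO2)c(c1)C(O)CCCCCCCCCCCc3ccc(C)o3
A1 | alternative 1 | 5-[(1S)-1-(tert-butyldimethylsilyloxy)-12-(5-methylfuran-2-yl)dodecyl]-7-hydroxy-2,2-dimethyl-4H-1,3-benzodioxin-4-one | CC1(C)OC(=O)c2c(O1)cc(O)cc2[C@H](CCCCCCCCCCCc3ccc(C)o3)O[Si](C)(C)C(C)(C)C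
A2 | alternative 1 | 6-[(5S)-5-(tert-butyldimethylsilyloxy)-16-(5-methylfuran-2-yl)-2,4-dioxohexadecyl]-2,2-dimethyl-4H-1,3-dioxin-4-one | CC1(C)OC(=O)C=C(CC(=O)CC(=O)[C@H](CCCCCCCCCCCc2ccc(C)o2)O[Si](C)(C)C(C)(C)C)O1
A3 | alternative 2 | methyl 2-[(1S)-1-(tert-butyldimethylsilyloxy)-13,16-dioxoheptadecyl]-4,6-dimethoxybenzoate | COc1cc(OC)c(C(=O)OC)c(c1)[C@H](CCCCCCCCCCCC(=O)CCC(C)=O)O[Si](C)(C)C(C)(C)C
A4 | alternative 2 | methyl (4S)-4-(tert-butyldimethylsilyloxy)-16,19-dioxoicos-2-ynoate | COC(=O)C#C[C@H](CCCCCCCCCCCC(=O)CCC(C)=O)O[Si](C)(C)C(C)(C)C
A5 | alternative 2 | 1,3-dimethoxycyclohexa-1,3-diene | COC1=CC(OC)=CCC1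
A6 | alternative 3 | (3S)-5,7-dimethoxy-3-{11-[2-[2-(2-methyl-1,3-dioxolan-2-yl)ethyl]-1,3-dioxolan-2-yl]undecyl}-2-benzofuran-1(3H)-one | COc1cc(OC)c2c(c1)[C@H](CCCCCCCCCCCC3(CCC4(C)OCCO4)OCCO3)OC2=O
A7 | alternative 3 | 12-[2-[2-(2-methyl-1,3-dioxolan-2-yl)ethyl]-1,3-dioxolan-2-yl]dodecyl N,N-diisopropylcarbamate | CC(C)N(C(C)C)C(=O)OCCCCCCCCCCCCC1(CCC2(C)OCCO2)OCCO1
A8 | alternative 3 | 2-iodo-3,5-dimethoxyphenyl trifluoromethanesulfonate | COc1cc(OC)c(I)c(OS(=O)(=O)C(F)(F)F)c1
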